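**Retrosynthetic overview**

1. 23 ⇐ tert-butyl ester 22 ⇐ C12–C13 by B-alkyl Suzuki coupling of the C9-vinyl decalin 19 with 3-bromobutenolide 20. 19 ⇐ trans-fused δ-lactone 15, whose ring (C8–C17(=O)–O–C12–C11–C9) is not in the target: it is opened at C12 by selenolate, reduced at C17 and eliminated to the vinyl group.
2. 15 ⇐ 7-hydroxy lactone 11 (dehydration, hydrogenation, epimerisation at C8). 11 ⇐ ring A aldehyde 9 + 5,6-dihydro-2H-pyran-2-one 10 in one iron-hydride radical–polar crossover annulation: Giese bond C9–C10 at the quaternary carbon, then aldol closure of ring B at C7–C8.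
3. Enabling feature: C8 lies between C7 and C9 and carries C17, and C9 is bonded to quaternary C10. With C17 at the acyl level, C8 is an enolate carbon and C9 a radical acceptor; C7 (as aldehyde on the ring A arm C5–C6) is the aldol partner; C17–O reaches C12 across C8–C9–C11, so the acceptor can be the cyclic lactone 10.
4. 9 ⇐ amide 8 ⇐ C4 methylation anti to the C5 side chain ⇐ Eschenmoser–Claisen rearrangement of the CBS-derived cyclohexenol 5 (1,3-chirality transfer sets C5) ⇐ enone 4 ⇐ 3-ethoxy-2-methylcyclohexenone 1.
5. Ring order: ring A (present in 1) → ring B together with the temporary lactone ring (step 7) → lactone ring opened (step 10) → butenolide ring attached as a preformed unit (step 13).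

Key step: step 7

Remark: labdane numbering is used for all ring A and bicyclic compounds (ring A = C1–C5, C10; ring B = C5–C10; C17 on C8; C18 = 4α-methyl; C19 = 4β-carboxyl; C20 on C10; side chain C11–C16), α/β refer to the usual drawing with C20 β, and the target is read as (4S,5R,8R,9S,10R), i.e. 8β-H with C17 equatorial.

**Step 1**
Reactants: 1 3-ethoxy-2-methylcyclohex-2-en-1-one
Product: 2 tert-butyl 4-ethoxy-3-methyl-2-oxocyclohex-3-ene-1-carboxylate (racemic)
Conditions: LiN(i-Pr)2 (2.1 equiv), THF, −78 °C; Boc2O, −78 → 0 °C; aq. NH4Cl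
Reagents that add atoms: di-tert-butyl dicarbonate, CC(C)(C)OC(=O)OC(=O)OC(C)(C)C
Why: kinetic α′-deprotonation of the vinylogous ester and C-acylation of the lithium enolate by the dicarbonate (Claisen-type acylation), the second equivalent of base taking up the acidic β-keto ester proton.

**Step 2**
Reactants: 2 tert-butyl 4-ethoxy-3-methyl-2-oxocyclohex-3-ene-1-carboxylate
Product: 4 tert-butyl 3-methyl-4-oxocyclohex-2-ene-1-carboxylate (racemic), via allylic alcohol 3 (not isolated)
Conditions: NaBH4, CeCl3·7H2O, MeOH, 0 °C; then 1 M HCl, THF, 0 °C → rt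
Reagents that add atoms: water, O
Why: Luche 1,2-reduction followed by acid hydrolysis of the enol ether with allylic transposition (Stork–Danheiser sequence) should give the 2-methyl enone with the ester carbon next to the enone β-carbon, cold dilute acid sparing the tert-butyl ester.

**Step 3**
Reactants: 4 tert-butyl 3-methyl-4-oxocyclohex-2-ene-1-carboxylate
Product: 5 tert-butyl (1RS,4R)-4-hydroxy-3-methylcyclohex-2-ene-1-carboxylate
Conditions: (S)-2-methyl-CBS-oxazaborolidine (10 mol%), BH3·SMe2 (0.7 equiv), THF, −20 °C; MeOH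
Reagents that add atoms: none
Why: Corey–Bakshi–Shibata reduction in which the 2-methylalkenyl arm acts as the large group, so the (S)-catalyst should give the (4R)-carbinol in both C1 epimers by reagent control; the epimeric ester carbon is corrected in step 5.

**Step 4**
Reactants: 5 tert-butyl (1RS,4R)-4-hydroxy-3-methylcyclohex-2-ene-1-carboxylate
Product: 7 tert-butyl (1RS,2S)-2-[2-(dimethylamino)-2-oxoethyl]-3-methylcyclohex-3-ene-1-carboxylate, via ketene N,O-acetal 6 (not isolated)
Conditions: MeC(OMe)2NMe2 (5 equiv), toluene, 110–120 °C, sealed tube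
Reagents that add atoms: N,N-dimethylacetamide dimethyl acetal, CN(C)C(C)(OC)OC
Why: Eschenmoser–Claisen rearrangement, whose suprafacial [3,3] shift forms the C5–C6 bond on the face that carried the C–O bond (1,3-chirality transfer, C5 set) and moves the alkene to C1=C10.

**Step 5**
Reactants: 7 tert-butyl (1RS,2S)-2-[2-(dimethylamino)-2-oxoethyl]-3-methylcyclohex-3-ene-1-carboxylate
Product: 8 tert-butyl (1S,2R)-2-[2-(dimethylamino)-2-oxoethyl]-1,3-dimethylcyclohex-3-ene-1-carboxylate
Conditions: KN(SiMe3)2 (1.2 equiv), THF, −78 °C; MeI, −78 → −40 °C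
Reagents that add atoms: iodomethane, CI
Why: ester enolate alkylation in which the silylamide should deprotonate only the ester α-CH (about five pK units more acidic than the amide α-CH2) and iodomethane enters anti to the adjacent C5 side chain, held pseudoaxial by allylic 1,3-strain with the exocyclic enolate, so that the methyl ends trans to the side chain (C4 S).

**Step 6**
Reactants: 8 tert-butyl (1S,2R)-2-[2-(dimethylamino)-2-oxoethyl]-1,3-dimethylcyclohex-3-ene-1-carboxylate
Product: 9 tert-butyl (1S,2R)-1,3-dimethyl-2-(2-oxoethyl)cyclohex-3-ene-1-carboxylate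
Conditions: Cp2Zr(H)Cl (1.6 equiv), THF, rt; silica gel/H2O
Reagents that add atoms: none
Why: chemoselective reduction of a tertiary amide to the aldehyde with Cp2Zr(H)Cl (addition of Zr–H across the amide C=O to a zirconated hemiaminal that collapses on work-up), the hindered tert-butyl ester and the trisubstituted alkene being left alone.

**Step 7**
Reactants: 9 tert-butyl (1S,2R)-1,3-dimethyl-2-(2-oxoethyl)cyclohex-3-ene-1-carboxylate; 10 5,6-dihydro-2H-pyran-2-one
Product: 11 tert-butyl 7β-hydroxy-13,14,15,16-tetranor-8αH-labdan-17,12-olid-19-oate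
Conditions: Fe(acac)3 (30 mol%), PhSiH3 (2.5 equiv), 10 (3 equiv), EtOH/ethylene glycol (5:1), 0 °C → rt, slow addition of 9
Reagents that add atoms: none
Why: Proposed new method: Hydrogen-atom transfer from an iron hydride to the trisubstituted C1=C10 alkene of 9 gives the tertiary C10 radical, which adds to the β-carbon (C9) of lactone 10 (Giese addition, C9–C10 bond); the resulting α-acyl radical is reduced by divalent iron to the lactone enolate (radical–polar crossover), whose C8 attacks the tethered C7 aldehyde. The closest known reaction type is the iron-hydride-initiated radical–polar crossover annulation of γ,δ-unsaturated aldehydes with enones and enals (conjugate addition, then aldol); what goes beyond it is the lactone acceptor, whose ester-level enolate has not been shown to close the aldol ring, although iron-hydride Giese additions to unsaturated esters and lactones are established. Ring B is closed by a 6-(enolexo)-exo-trig aldol that forms C7–C8, while the lactone ring is brought in intact and ends fused to ring B at C8–C9. C10 is controlled by attack on the α face, anti to the vicinal C5 side chain and away from the β-oriented C4 ester, so that C20 ends β (trans-decalin); C9 is controlled by the staggered addition geometry in which H9 lies between C1 and C5 and the flat C8, not the C11 methylene, sits next to the bulkier C5 (the only rotamer from which C8 can reach C7), giving 9α-H; C7 and C8 should arise as the 7β-hydroxy cis-fused lactone from a chelated chair aldol of the cyclic E-enolate, and both are erased or corrected in steps 8 and 9. The step needs hydrogen-atom transfer to the electron-rich alkene and not to the electron-poor lactone alkene (polarity matching, 10 in excess), and aldol closure faster than enolate protonation, which the six-membered transition state with the aldehyde held next to C8 should secure.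

**Step 8**
Reactants: 11 tert-butyl 7β-hydroxy-13,14,15,16-tetranor-8αH-labdan-17,12-olid-19-oate
Product: 13 tert-butyl 13,14,15,16-tetranorlabd-7-en-17,12-olid-19-oate, via mesylate 12 (not isolated)
Conditions: MsCl, Et3N, CH2Cl2, 0 °C; then DBU, rt
Reagents that add atoms: none
Why: E1cB β-elimination of the β-mesyloxy lactone through the lactone enolate should give the conjugated C7=C8 alkene, removing the auxiliary C7 oxygen and converging any C7/C8 epimers.

**Step 9**
Reactants: 13 tert-butyl 13,14,15,16-tetranorlabd-7-en-17,12-olid-19-oate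
Product: 15 tert-butyl 13,14,15,16-tetranor-8βH-labdan-17,12-olid-19-oate, via cis-fused lactone 14 (not isolated)
Conditions: H2 (1 atm), Pd/C, EtOAc, rt; filter; then KOt-Bu (0.3 equiv), t-BuOH/THF, rt
Reagents that add atoms: none
Why: heterogeneous hydrogenation should add to the less hindered α face (opposite the axial C20 methyl), and base equilibration through the lactone enolate then moves C17 from the axial position (1,3-diaxial to C20) to the equatorial one, giving the trans-fused lactone with 8β-H under thermodynamic control.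

**Step 10**
Reactants: 15 tert-butyl 13,14,15,16-tetranor-8βH-labdan-17,12-olid-19-oate
Product: 16 19-tert-butyl hydrogen 12-(phenylselanyl)-13,14,15,16-tetranor-8βH-labdane-17,19-dioate
Conditions: (PhSe)2, Na, THF, reflux; then 15, HMPA, reflux; 1 M HCl
Reagents that add atoms: diphenyl diselenide, c1ccc(cc1)[Se][Se]c1ccccc1
Why: sodium metal reduces the diselenide in the flask to sodium benzeneselenolate, a soft nucleophile that opens the lactone by SN2 attack at the primary carbinol carbon C12 (alkyl–oxygen cleavage); this differentiates the two ends of the temporary ring, and the tert-butyl ester offers no carbon open to SN2 attack.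

**Step 11**
Reactants: 16 19-tert-butyl hydrogen 12-(phenylselanyl)-13,14,15,16-tetranor-8βH-labdane-17,19-dioate
Product: 17 tert-butyl 17-hydroxy-12-(phenylselanyl)-13,14,15,16-tetranor-8βH-labdan-19-oate
Conditions: BH3·THF (2.5 equiv), THF, 0 °C → rt; MeOH
Reagents that add atoms: none
Why: borane reduction of a carboxylic acid through its acyloxyborane is much faster than reduction of the hindered tert-butyl ester, and the selenide is inert.

**Step 12**
Reactants: 17 tert-butyl 17-hydroxy-12-(phenylselanyl)-13,14,15,16-tetranor-8βH-labdan-19-oate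
Product: 19 tert-butyl 17-hydroxy-13,14,15,16-tetranor-8βH-labd-11-en-19-oate, via selenoxide 18 (not isolated)
Conditions: 30% H2O2, pyridine, THF, 0 → 50 °C
Reagents that add atoms: none
Why: oxidation of the selenide and syn-elimination of the selenoxide should give the terminal C11=C12 alkene.

**Step 13**
Reactants: 19 tert-butyl 17-hydroxy-13,14,15,16-tetranor-8βH-labd-11-en-19-oate; 20 3-bromofuran-2(5H)-one
Product: 22 tert-butyl 17-hydroxy-8βH-labd-13-en-16,15-olid-19-oate, via bis-boron adduct 21 (not isolated)
Conditions: 9-BBN (2.5 equiv), THF, 0 °C → rt; then 20, Pd(dppf)Cl2 (10 mol%), AsPh3, Cs2CO3, DMF/H2O, rt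
Reagents that add atoms: none
Why: anti-Markovnikov hydroboration places boron on C12, and B-alkyl Suzuki–Miyaura coupling with the α-bromobutenolide (oxidative addition of zerovalent palladium into C–Br, transmetalation, reductive elimination) forms C12–C13 with the butenolide alkene already in place.

**Step 14**
Reactants: 22 tert-butyl 17-hydroxy-8βH-labd-13-en-16,15-olid-19-oate
Product: 23 17-hydroxy-8βH-labd-13-en-16,15-olid-19-oic acid (target)
Conditions: TFA/CH2Cl2 (1:3), 0 °C → rt; then NaHCO3, MeOH/H2O (cleaves any trifluoroacetate)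
Reagents that add atoms: none
Why: acidolysis of the tert-butyl ester by alkyl–oxygen cleavage (tert-butyl cation, loss of isobutene) does not depend on access to the hindered axial carbonyl and should leave the butenolide and the primary alcohol intact.

**Compound list**

1 | 3-ethoxy-2-methylcyclohex-2-en-1-one | CCOC1=C(C)C(=O)CCC1 | starting material
2 | tert-butyl 4-ethoxy-3-methyl-2-oxocyclohex-3-ene-1-carboxylate (racemic) | CCOC1=C(C)C(=O)C(C(=O)OC(C)(C)C)CC1 | intermediate
3 | tert-butyl 4-ethoxy-2-hydroxy-3-methylcyclohex-3-ene-1-carboxylate (diastereomer mixture; not isolated) | CCOC1=C(C)C(O)C(C(=O)OC(C)(C)C)CC1 | intermediate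
4 | tert-butyl 3-methyl-4-oxocyclohex-2-ene-1-carboxylate (racemic) | CC1=CC(C(=O)OC(C)(C)C)CCC1=O | intermediate
5 | tert-butyl (1RS,4R)-4-hydroxy-3-methylcyclohex-2-ene-1-carboxylate | O[C@@H]1CCC(C(=O)OC(C)(C)C)C=C1C | intermediate
6 | tert-butyl (1RS,4R)-4-{[1-(dimethylamino)ethenyl]oxy}-3-methylcyclohex-2-ene-1-carboxylate (ketene N,O-acetal; not isolated) | C=C(N(C)C)O[C@@H]1CCC(C(=O)OC(C)(C)C)C=C1C | intermediate
7 | tert-butyl (1RS,2S)-2-[2-(dimethylamino)-2-oxoethyl]-3-methylcyclohex-3-ene-1-carboxylate | CC1=CCCC(C(=O)OC(C)(C)C)[C@@H]1CC(=O)N(C)C | intermediate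
8 | tert-butyl (1S,2R)-2-[2-(dimethylamino)-2-oxoethyl]-1,3-dimethylcyclohex-3-ene-1-carboxylate | CC1=CCC[C@](C)(C(=O)OC(C)(C)C)[C@@H]1CC(=O)N(C)C | intermediate
9 | tert-butyl (1S,2R)-1,3-dimethyl-2-(2-oxoethyl)cyclohex-3-ene-1-carboxylate | CC1=CCC[C@](C)(C(=O)OC(C)(C)C)[C@@H]1CC=O | intermediate
10 | 5,6-dihydro-2H-pyran-2-one | O=C1C=CCCO1 | starting material
11 | tert-butyl 7β-hydroxy-13,14,15,16-tetranor-8αH-labdan-17,12-olid-19-oate (5α-H; 9α-H; 10β-methyl; δ-lactone cis-fused to ring B; expected major C7/C8 isomer) | C[C@]12CCC[C@](C)(C(=O)OC(C)(C)C)[C@@H]1C[C@H](O)[C@@H]3C(=O)OCC[C@H]23 | intermediate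
12 | 7β-methanesulfonate of 11 (not isolated) | C[C@]12CCC[C@](C)(C(=O)OC(C)(C)C)[C@@H]1C[C@H](OS(C)(=O)=O)[C@@H]3C(=O)OCC[C@H]23 | intermediate
13 | tert-butyl 13,14,15,16-tetranorlabd-7-en-17,12-olid-19-oate | C[C@]12CCC[C@](C)(C(=O)OC(C)(C)C)[C@@H]1CC=C3C(=O)OCC[C@H]23 | intermediate
14 | tert-butyl 13,14,15,16-tetranor-8αH-labdan-17,12-olid-19-oate (cis-fused lactone; not isolated) | C[C@]12CCC[C@](C)(C(=O)OC(C)(C)C)[C@@H]1CC[C@@H]3C(=O)OCC[C@H]23 | intermediate
15 | tert-butyl 13,14,15,16-tetranor-8βH-labdan-17,12-olid-19-oate (trans-fused lactone) | C[C@]12CCC[C@](C)(C(=O)OC(C)(C)C)[C@@H]1CC[C@H]3C(=O)OCC[C@H]23 | intermediate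
16 | 19-tert-butyl hydrogen 12-(phenylselanyl)-13,14,15,16-tetranor-8βH-labdane-17,19-dioate | C[C@]12CCC[C@](C)(C(=O)OC(C)(C)C)[C@@H]1CC[C@@H](C(=O)O)[C@@H]2CC[Se]c1ccccc1 | intermediate
17 | tert-butyl 17-hydroxy-12-(phenylselanyl)-13,14,15,16-tetranor-8βH-labdan-19-oate | C[C@]12CCC[C@](C)(C(=O)OC(C)(C)C)[C@@H]1CC[C@@H](CO)[C@@H]2CC[Se]c1ccccc1 | intermediate
18 | selenoxide of 17 (not isolated) | C[C@]12CCC[C@](C)(C(=O)OC(C)(C)C)[C@@H]1CC[C@@H](CO)[C@@H]2CC[Se](=O)c1ccccc1 | intermediate
19 | tert-butyl 17-hydroxy-13,14,15,16-tetranor-8βH-labd-11-en-19-oate | C[C@]12CCC[C@](C)(C(=O)OC(C)(C)C)[C@@H]1CC[C@@H](CO)[C@@H]2C=C | intermediate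
20 | 3-bromofuran-2(5H)-one | O=C1OCC=C1Br | starting material
21 | bis-boron adduct of 19: C12 B-alkyl-9-BBN with the C17 hydroxyl as its 9-BBN borinate (not isolated) | C[C@]12CCC[C@](C)(C(=O)OC(C)(C)C)[C@@H]1CC[C@@H](COB1C3CCCC1CCC3)[C@@H]2CCB1C2CCCC1CCC2 | intermediate
22 | tert-butyl 17-hydroxy-8βH-labd-13-en-16,15-olid-19-oate | C[C@]12CCC[C@](C)(C(=O)OC(C)(C)C)[C@@H]1CC[C@@H](CO)[C@@H]2CCC1=CCOC1=O | intermediate
23 | (1S,4aR,5S,6R,8aR)-6-(hydroxymethyl)-1,4a-dimethyl-5-[2-(2-oxo-2,5-dihydrofuran-3-yl)ethyl]decahydronaphthalene-1-carboxylic acid (17-hydroxy-8βH-labd-13-en-16,15-olid-19-oic acid) | C[C@]12CCC[C@](C)(C(=O)O)[C@@H]1CC[C@@H](CO)[C@@H]2CCC1=CCOC1=O | target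

**Step count and risks**

Total step count: 14. Longest linear sequence: 14 steps (1 → 23); 10 and 20 are used as purchased.

Steps most likely to fail:

1. Step 7. The iron enolate may be protonated by the alcoholic medium before it closes onto the aldehyde, or the free aldehyde may be consumed by acetalisation or reduction, so that only open-chain conjugate adduct forms; facial selectivity at C9/C10 may also erode. The fallback separates the radical coupling from the ring closure and uses known reaction types only. It sets out from 9: acetalisation (HC(OMe)3, PPTS, MeOH) should give the dimethyl acetal F1. The iron-hydride reductive coupling with 10 (Fe(acac)3, PhSiH3, EtOH), now without a free aldehyde, should give the open-chain Giese adduct F2. LiN(i-Pr)2/Me3SiCl converts the lactone into the silyl ketene acetal F3, and catalytic Me3SiOTf closes ring B by an intramolecular Mukaiyama aldol onto the acetal-derived oxocarbenium ion to give the 7-methoxy lactone F4. E1cB loss of methanol (KOt-Bu, THF, 0 °C) comes back to the route at 13.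

2. Step 13. Base-mediated ring opening or isomerisation of the bromobutenolide may outrun transmetalation of the hindered alkylborane, or the alkylborane may protodeboronate. The fallback builds the butenolide by enolate alkylation and sulfoxide elimination. It sets out from 19: silylation (TBSCl, imidazole) should give the silyl ether F5. Hydroboration with 9-BBN gives the B-alkyl-9-BBN adduct F6 (not isolated), and iodinolysis (I2, NaOMe) gives the primary iodide F7. Alkylation of the lithium enolate of 3-(phenylthio)dihydrofuran-2(3H)-one (LiN(SiMe3)2, THF/HMPA) gives the sulfide F8. Oxidation (mCPBA, −78 °C) gives the sulfoxide F9, which on heating in toluene should undergo syn-elimination to the endocyclic butenolide silyl ether F10. Aqueous TFA removes both the silyl ether and the tert-butyl ester and comes back to the route at 23.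

3. Step 4. The ring hydrogen of 5 that is both α to the ester and allylic may be removed under the hot, weakly basic amide-acetal conditions, so that 1,4-elimination to a cyclohexadiene ester or alkene migration into conjugation competes with the sigmatropic shift. The fallback installs the quaternary centre before the rearrangement, so that no such hydrogen is present. It sets out from 2: C-methylation (K2CO3, MeI, acetone) should give the quaternary keto ester F11 (racemic). Luche reduction gives the allylic alcohol F12 (not isolated), and acid transposition as in step 2 gives the enone F13 (racemic). Reduction with (S)-2-methyl-CBS-oxazaborolidine/BH3·SMe2 should give the two (4R)-carbinols, one from each enantiomer of F13: the cis carbinol F14 (hydroxyl cis to the ester), which is kept, and the trans carbinol F15, which is separated by chromatography and set aside. Eschenmoser–Claisen rearrangement of F14 through the ketene N,O-acetal F16 (not isolated) comes back to the route at 8. This path gives up the half of the material that falls to the trans isomer and trades throughput for robustness.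

**Further compounds**

F1 | step 7 | tert-butyl (1S,2R)-2-(2,2-dimethoxyethyl)-1,3-dimethylcyclohex-3-ene-1-carboxylate | CC1=CCC[C@](C)(C(=O)OC(C)(C)C)[C@@H]1CC(OC)OC
F2 | step 7 | open-chain Giese adduct: dimethyl acetal with the δ-lactone attached through C9 to quaternary C10 (9α-H, 10β-methyl) | C[C@@]1(CCC[C@](C)(C(=O)OC(C)(C)C)[C@@H]1CC(OC)OC)[C@H]1CCOC(=O)C1
F3 | step 7 | trimethylsilyl ketene acetal of F2 | C[C@@]1(CCC[C@](C)(C(=O)OC(C)(C)C)[C@@H]1CC(OC)OC)[C@H]1CCOC(O[Si](C)(C)C)=C1
F4 | step 7 | tert-butyl 7-methoxy-13,14,15,16-tetranorlabdan-17,12-olid-19-oate (C7/C8 epimer mixture) | C[C@]12CCC[C@](C)(C(=O)OC(C)(C)C)[C@@H]1CC(OC)C3C(=O)OCC[C@H]23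
F5 | step 13 | tert-butyldimethylsilyl ether of 19 | C[C@]12CCC[C@](C)(C(=O)OC(C)(C)C)[C@@H]1CC[C@@H](CO[Si](C)(C)C(C)(C)C)[C@@H]2C=C
F6 | step 13 | C12 B-alkyl-9-BBN adduct of F5 (not isolated) | C[C@]12CCC[C@](C)(C(=O)OC(C)(C)C)[C@@H]1CC[C@@H](CO[Si](C)(C)C(C)(C)C)[C@@H]2CCB1C2CCCC1CCC2
F7 | step 13 | C12 iodide: tert-butyl 17-(tert-butyldimethylsilyloxy)-12-iodo-13,14,15,16-tetranor-8βH-labdan-19-oate | C[C@]12CCC[C@](C)(C(=O)OC(C)(C)C)[C@@H]1CC[C@@H](CO[Si](C)(C)C(C)(C)C)[C@@H]2CCI
F8 | step 13 | α-(phenylthio)-γ-butyrolactone alkylated at C13 (C13 epimer mixture) | C[C@]12CCC[C@](C)(C(=O)OC(C)(C)C)[C@@H]1CC[C@@H](CO[Si](C)(C)C(C)(C)C)[C@@H]2CCC1(Sc2ccccc2)CCOC1=O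
F9 | step 13 | sulfoxide of F8 | C[C@]12CCC[C@](C)(C(=O)OC(C)(C)C)[C@@H]1CC[C@@H](CO[Si](C)(C)C(C)(C)C)[C@@H]2CCC1(S(=O)c2ccccc2)CCOC1=O
F10 | step 13 | tert-butyldimethylsilyl ether of 22 | C[C@]12CCC[C@](C)(C(=O)OC(C)(C)C)[C@@H]1CC[C@@H](CO[Si](C)(C)C(C)(C)C)[C@@H]2CCC1=CCOC1=O
F11 | step 4 | tert-butyl 4-ethoxy-1,3-dimethyl-2-oxocyclohex-3-ene-1-carboxylate (racemic) | CCOC1=C(C)C(=O)C(C)(C(=O)OC(C)(C)C)CC1
F12 | step 4 | tert-butyl 4-ethoxy-2-hydroxy-1,3-dimethylcyclohex-3-ene-1-carboxylate (diastereomer mixture; not isolated) | CCOC1=C(C)C(O)C(C)(C(=O)OC(C)(C)C)CC1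
F13 | step 4 | tert-butyl 1,3-dimethyl-4-oxocyclohex-2-ene-1-carboxylate (racemic) | CC1=CC(C)(C(=O)OC(C)(C)C)CCC1=O
F14 | step 4 | tert-butyl (1S,4R)-4-hydroxy-1,3-dimethylcyclohex-2-ene-1-carboxylate (cis carbinol) | O[C@@H]1CC[C@](C)(C(=O)OC(C)(C)C)C=C1C
F15 | step 4 | tert-butyl (1R,4R)-4-hydroxy-1,3-dimethylcyclohex-2-ene-1-carboxylate (trans carbinol, set aside) | O[C@@H]1CC[C@@](C)(C(=O)OC(C)(C)C)C=C1C
F16 | step 4 | tert-butyl (1S,4R)-4-{[1-(dimethylamino)ethenyl]oxy}-1,3-dimethylcyclohex-2-ene-1-carboxylate (ketene N,O-acetal; not isolated) | C=C(N(C)C)O[C@@H]1CC[C@](C)(C(=O)OC(C)(C)C)C=C1C
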